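# The target by annulation of a symmetric aryne with a chiral bromo alkoxide

Compound numbers are those of the route (steps 1 to 9) and of the compound list below.

## Analysis of the target

The target is an isoflavan quinone. A 6,7-dimethoxychroman (benzene ring A fused to the dihydropyran ring C) carries at C3 a 2,3-dimethoxy-1,4-benzoquinone (ring B), bonded through the quinone carbon that is C1' in isoflavan numbering. The only stereocentre is C3, which the SMILES defines as (S) (C2 > C1' > C4 > H). It lies between the two methylene groups C2 and C4, so there is no relative stereochemistry to control and no neighbouring functional group to direct its formation. The two arms differ only in where they end (O1 on C2, the arene carbon C4a on C4), so the centre has to be set on a precursor in which the arms are clearly different. The quinone is the sensitive group: it is electrophilic, redox-active and base-labile, and once it exists the C3–H can be lost through tautomerisation towards a quinone methide. Ring B should therefore travel as a protected 2'-phenol with a free para position (C5') and be oxidised last. Ring A is a 1,2,4-trioxygenated benzene with O1 and the 6-methoxy group para to each other, so oxidants that demethylate para-dialkoxyarenes must be avoided at the end. The plan rests on one feature: ring A is joined to ring C through two adjacent carbons, C8a (to O1) and C4a (to C4), and its 6,7-dimethoxy pattern is symmetric with respect to them, so ring A is the adduct of 4,5-dimethoxybenzyne with an oxygen nucleophile and a carbon electrophile.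

## Retrosynthetic reasoning

**Target 18 to phenol 17.** The C5'–O bond and the quinone oxidation level are removed first. In 17 the hydroxyl at C2' has both ortho positions blocked (C1' by the chroman, C3' by methoxy) and the para position C5' free, so a phenol-selective nitroxyl-radical oxidation (Teuber reaction) can only give the para-quinone. Ring A has no free hydroxyl and should be left alone. Doing this last keeps the base- and nucleophile-sensitive quinone, and the labile C3–H beside it, out of every other step.

**Phenol 17 to MOM ether 16.** The phenol is masked as its methoxymethyl ether. This group does three jobs: it directs the metalation that defines C1', it is inert to hydride, fluoride and carbanions, and it comes off by acid methanolysis, which the methyl ethers and the chroman tolerate.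

**Chroman 16 to bromo alcohol 11 and silyl triflate 12 (key disconnection).** C8a–O1 and C4–C4a are cut together. Both bonds end on neighbouring carbons of ring A, so ring A becomes the aryne 14, released from the purchasable precursor 12, and the rest is a three-carbon unit with oxygen on one arm and bromide on the other. Because 14 is symmetric, it does not matter which aryne carbon receives the oxygen. The cut passes beside the stereocentre, not through it. Cutting O1–C2 alone would require a separately built ring-A phenol bearing an ortho carbon chain, and cutting C3–C1' would require an enantioselective sp3–sp2 coupling. In the forward direction alkoxide 13 must add to 14, and the aryl anion 15 must alkylate itself on the primary bromide before it finds a proton.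

**Bromo alcohol 11 to silyl ether bromide 10 to alcohol 9.** These are functional-group changes. In 11 the stereocentre is defined only by which arm carries OH and which carries Br, so bromide goes onto the free hydroxymethyl arm of 9 and the other arm is then desilylated. The gain is a monoprotected 2-aryl-1,3-propanediol. Either enantiomer of such a diol derivative can be led to 11 by choosing the order in which the arms are handled.

**Alcohol 9 to alkene 7.** The C3–H bond and the terminal C–O bond are cut, which corresponds to an enantioselective anti-Markovnikov hydroboration–oxidation of a 1,1-disubstituted aryl alkene through boronate 8. The forward reaction has to distinguish the two faces of an alkene whose substituents are an aryl group and a silyloxymethyl group. The stereocentre is created when hydrogen is delivered to the internal carbon.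

**Alkene 7 to MOM ether 2 and vinyl bromide 4.** The sp2–sp2 bond C3–C1' is cut. The position ortho to the MOM group of 2 is exactly C1', so directed lithiation (5), transmetalation to zinc (6) and Negishi coupling with 4 join the fragments in one operation. Compounds 2 and 4 come from phenol 1 and bromo alcohol 3 by routine protection.

## Alternatives that were turned down

**Alternative 1:** The cut is at C3–C1', with a temporary C4–O bond to the future 2'-oxygen. Ring B arrives as 2,3-dimethoxy-1,4-benzoquinone A2 and rings A and C as 6,7-dimethoxy-2H-chromene A1. A chiral titanium Lewis acid of the TADDOL type would activate A2, and C3 of A1 would add to an unsubstituted quinone carbon. The C4 cation, stabilised by O1 and the 7-methoxy group, would be captured by the neighbouring quinone oxygen to give the cis-fused pterocarpan A3. Hydrogenolysis of the benzylic C–O bond and reoxidation would finish the target.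
- For it: it is very convergent, the whole route would be about half as long as the chosen one, ring B arrives with its full oxygen pattern, and the reaction class is known.
- Against it: A2 carries two donor methoxy groups and is a weak electrophile. The cationic intermediate can also collapse through carbon to cyclobutane or bridged adducts. A1 is an acid-sensitive, electron-rich styrene that oligomerises under Lewis acids. Enantiocontrol depends on a stoichiometric chiral titanium complex in the same event that forms the C–C bond.
- Comparison: alternative 1 is clearly stronger in step economy. The chosen strategy instead separates enantiocontrol (a catalytic reaction on a simple alkene, with an enzymatic backup) from ring construction, has no competing cycloaddition modes, and keeps every intermediate a stable aromatic ether until the last step.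

**Alternative 2:** C3–C4 and O1–C2 are cut. Arylacetaldehyde A4 would form an enamine with a diarylprolinol silyl ether. This adds to the ortho-quinone methide A6 released by base from sulfone A5, and the phenoxide closes onto the aldehyde carbon to give lactol A7. Reductive removal of the lactol hydroxyl, debenzylation and phenol oxidation would follow.
- For it: the key step is organocatalytic, forms the stereocentre and ring C together, and has close precedent with simple aldehydes.
- Against it: C3 of A7 is alpha to a masked aldehyde and also benzylic. Ring-opening of the lactol gives an alpha-aryl aldehyde that the amine catalyst and the base can enolise, so the enantiomeric purity is at risk in the step that creates it. It is at risk again in the ionic reduction, whose oxocarbenium ion can lose the C3 proton. A4 is prone to self-condensation, and both fragments need several steps.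
- Comparison: the overall length is similar, and alternative 2 is stronger in that its key step is not new. The chosen strategy never places a carbonyl or cation next to C3 after it is set.

**Alternative 3:** Only O1–C8a is cut. Catechol A8 would be oxidised to ortho-quinone A9. The primary hydroxyl adds to the ring carbon next to the side chain, as catecholamine side chains do, and tautomerisation gives the chroman-6,7-diol A10. Double O-methylation, MOM removal and phenol oxidation would follow.
- For it: the reagents are cheap, no strong base is needed, and the cyclisation mode is biomimetic.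
- Against it: an alcohol is a much weaker nucleophile than an amine, while ortho-quinones with a benzylic CH2 tautomerise readily to quinone methides and polymerise. A10 is more easily oxidised than A8, so over-oxidation is built in. A8 needs the same acyclic stereocentre as the chosen route, plus a separately made C4–C4a bond and catechol protection orthogonal to MOM, and the two methyl groups must be added afterwards.
- Comparison: the key step forms one bond where the aryne annulation forms two. The chosen strategy brings ring A in with its methyl ethers in place and avoids oxidation-prone catechols. Alternative 3 is stronger only in that its chemistry carries less mechanistic uncertainty per step.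

Key step: step 7

## Remarks and assumptions

- Configuration: read from the SMILES, C3 of the target is (S). All chroman intermediates are drawn and named accordingly.
- Ligand: L* is (S)-4-tert-butyl-2-{6-[1-(2,6-diisopropylphenylimino)ethyl]pyridin-2-yl}-4,5-dihydrooxazole, and CoCl2(L*) is its cobalt dichloride complex.
- Assumption: the (S)-ligand is taken to deliver (R)-9. If the catalyst shows the opposite sense on alkene 7, the (R)-ligand is used and nothing else changes.

## Route

Step 1
Reactants: 1 2,3-dimethoxyphenol
Product: 2 1,2-dimethoxy-3-(methoxymethoxy)benzene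
Conditions: MOMCl, iPr2NEt, CH2Cl2, 0 °C → rt
Reagents that add atoms: chloromethyl methyl ether, COCCl
Why: O-alkylation of the phenol by the reactive alpha-chloro ether gives the MOM acetal. The group later directs the ortho-metalation and withstands organometallic, hydride, fluoride and carbanion conditions.

Step 2
Reactants: 3 2-bromoprop-2-en-1-ol
Product: 4 [(2-bromoprop-2-en-1-yl)oxy](tert-butyl)dimethylsilane
Conditions: TBSCl, imidazole, CH2Cl2, rt
Reagents that add atoms: tert-butyldimethylsilyl chloride, CC(C)(C)[Si](C)(C)Cl
Why: Imidazole-promoted silylation of a primary allylic alcohol. The silyl ether removes the acidic proton before the organozinc coupling and later marks one of the two arms.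

Step 3
Reactants: 2 1,2-dimethoxy-3-(methoxymethoxy)benzene; 4 [(2-bromoprop-2-en-1-yl)oxy](tert-butyl)dimethylsilane
Product: 7 tert-butyl({2-[3,4-dimethoxy-2-(methoxymethoxy)phenyl]prop-2-en-1-yl}oxy)dimethylsilane, via aryllithium 5 (not isolated), via arylzinc chloride 6 (not isolated)
Conditions: nBuLi, TMEDA, THF, 0 °C; ZnCl2, 0 °C → rt; then 4, Pd(PPh3)4 (3 mol%), THF, 50 °C
Reagents that add atoms: none
Why: Directed ortho-metalation occurs beside the chelating MOM group, which outranks methoxy as a director, so the metal sits at the future C1'. Transmetalation to zinc and Negishi coupling with the vinyl bromide (oxidative addition to zerovalent palladium, transmetalation, reductive elimination) form the C3–C1' bond.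

Step 4
Reactants: 7 tert-butyl({2-[3,4-dimethoxy-2-(methoxymethoxy)phenyl]prop-2-en-1-yl}oxy)dimethylsilane
Product: 9 (2R)-3-{[tert-butyl(dimethyl)silyl]oxy}-2-[3,4-dimethoxy-2-(methoxymethoxy)phenyl]propan-1-ol, via pinacol boronate 8 (not isolated)
Conditions: CoCl2(L*) (2 mol%), NaBHEt3 (6 mol%), HBpin (1.2 equiv), THF, rt; then H2O2, NaOH aq, THF, 0 °C
Reagents that add atoms: hydrogen peroxide, OO
Why: Cobalt-catalysed enantioselective anti-Markovnikov hydroboration of a 1,1-disubstituted aryl alkene, followed by oxidation of the C–B bond. The cobalt hydride delivers hydrogen to the internal carbon from the face selected by the chiral ligand, which tells the flat aryl group from the silyloxymethyl arm, and this sets C3. The oxidation takes place at the CH2 carbon and does not touch the stereocentre.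

Step 5
Reactants: 9 (2R)-3-{[tert-butyl(dimethyl)silyl]oxy}-2-[3,4-dimethoxy-2-(methoxymethoxy)phenyl]propan-1-ol
Product: 10 {(2S)-3-bromo-2-[3,4-dimethoxy-2-(methoxymethoxy)phenyl]propoxy}(tert-butyl)dimethylsilane
Conditions: CBr4, PPh3, 2,6-lutidine, CH2Cl2, 0 °C
Reagents that add atoms: carbon tetrabromide, BrC(Br)(Br)Br
Why: Appel reaction: bromide displaces the alkoxyphosphonium group at the primary carbon by SN2, one carbon away from the stereocentre. The descriptor changes from R to S only because the priorities change. The amine buffer protects the MOM and silyl ethers from traces of HBr.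

Step 6
Reactants: 10 {(2S)-3-bromo-2-[3,4-dimethoxy-2-(methoxymethoxy)phenyl]propoxy}(tert-butyl)dimethylsilane
Product: 11 (2S)-3-bromo-2-[3,4-dimethoxy-2-(methoxymethoxy)phenyl]propan-1-ol
Conditions: HF·pyridine, pyridine, THF, 0 °C → rt
Reagents that add atoms: none
Why: Fluoride-driven desilylation of a primary silyl ether. The buffered, non-basic reagent is chosen because a basic fluoride source could eliminate HBr across the benzylic C–H or close the four-membered ether, and stronger acid would cleave the aryl MOM ether.

Step 7
Reactants: 11 (2S)-3-bromo-2-[3,4-dimethoxy-2-(methoxymethoxy)phenyl]propan-1-ol; 12 4,5-dimethoxy-2-(trimethylsilyl)phenyl trifluoromethanesulfonate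
Product: 16 (3S)-3-[3,4-dimethoxy-2-(methoxymethoxy)phenyl]-6,7-dimethoxy-3,4-dihydro-2H-chromene, via potassium alkoxide 13 (not isolated), via 4,5-dimethoxybenzyne 14 (not isolated), via aryl anion 15 (not isolated)
Conditions: KH (1.05 equiv), THF, −20 °C; then CsF (3 equiv), 18-crown-6 (3 equiv), 12 (1.5 equiv, added over 1 h), THF, −20 °C → rt
Reagents that add atoms: none
Why: Proposed new method: KH converts 11 into alkoxide 13 with loss of H2, so no O–H acid remains; fluoride then removes the silyl group of 12 and triflate leaves to release the symmetric aryne 14, to which 13 adds to form C8a–O1 and the ortho-alkoxy aryl anion 15, which displaces the primary bromide to form C4–C4a. The closest known reaction types are O-arylation by arynes with intramolecular capture of the aryl anion by a carbonyl group, and the Parham cycloalkylation of ortho-lithiated aryl 3-bromopropyl ethers, which shows that such an anion closes a chroman ring readily. Ring C closes in the 6-exo-tet mode, by in-line attack on the CH2–Br carbon. No stereocentre is formed; C3 lies between two methylene groups, takes no part in either bond formation, and its benzylic C–H is less acidic than the aryl C–H that corresponds to 15, so its configuration should be carried through. Regioselectivity does not arise because the two aryne carbons are equivalent. Two chemoselectivities are needed: cyclisation of 15 ahead of protonation, secured by the absence of protic partners and of acidic solvents or cations (THF and crown-complexed K+ and Cs+ instead of MeCN or tetraalkylammonium), and aryne capture by 13 ahead of 4-exo-tet closure to the four-membered ether, secured by generating the aryne quickly at low temperature, where the strained four-membered transition state is slow.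

Step 8
Reactants: 16 (3S)-3-[3,4-dimethoxy-2-(methoxymethoxy)phenyl]-6,7-dimethoxy-3,4-dihydro-2H-chromene
Product: 17 6-[(3S)-6,7-dimethoxy-3,4-dihydro-2H-chromen-3-yl]-2,3-dimethoxyphenol
Conditions: HCl (conc., 5 equiv), MeOH, 40 °C
Reagents that add atoms: none
Why: Acid-catalysed acetal exchange. Methanol takes up the CH2 unit as dimethoxymethane, so no formaldehyde-type electrophile is left to attack the electron-rich rings. The aryl methyl ethers, the chroman and the non-acidic C3–H are unaffected.

Step 9
Reactants: 17 6-[(3S)-6,7-dimethoxy-3,4-dihydro-2H-chromen-3-yl]-2,3-dimethoxyphenol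
Product: 18 5-[(3S)-6,7-dimethoxy-3,4-dihydro-2H-chromen-3-yl]-2,3-dimethoxycyclohexa-2,5-diene-1,4-dione
Conditions: (KSO3)2NO (2.5 equiv), KH2PO4 aq (pH 6), acetone/H2O, 0 °C → rt
Reagents that add atoms: potassium nitrosodisulfonate, [K+].[K+].[O]N(S(=O)(=O)[O-])S(=O)(=O)[O-]
Why: Teuber oxidation: one nitroxyl radical abstracts the phenolic hydrogen, a second couples at the free para carbon C5', and loss of imidodisulfonate gives the para-quinone. The reagent attacks only free phenols, so the para-dialkoxy ring A should survive, and the weakly acidic buffer guards C3 against base-induced tautomerisation.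

## Compound list

1 | 2,3-dimethoxyphenol | COc1cccc(O)c1OC | starting material
2 | 1,2-dimethoxy-3-(methoxymethoxy)benzene | COCOc1cccc(OC)c1OC | intermediate
3 | 2-bromoprop-2-en-1-ol | C=C(Br)CO | starting material
4 | [(2-bromoprop-2-en-1-yl)oxy](tert-butyl)dimethylsilane | C=C(Br)CO[Si](C)(C)C(C)(C)C | intermediate
5 | [3,4-dimethoxy-2-(methoxymethoxy)phenyl]lithium | [Li]c1ccc(OC)c(OC)c1OCOC | intermediate
6 | chloro[3,4-dimethoxy-2-(methoxymethoxy)phenyl]zinc | Cl[Zn]c1ccc(OC)c(OC)c1OCOC | intermediate
7 | tert-butyl({2-[3,4-dimethoxy-2-(methoxymethoxy)phenyl]prop-2-en-1-yl}oxy)dimethylsilane | C=C(CO[Si](C)(C)C(C)(C)C)c1ccc(OC)c(OC)c1OCOC | intermediate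
8 | tert-butyl{(2S)-2-[3,4-dimethoxy-2-(methoxymethoxy)phenyl]-3-(4,4,5,5-tetramethyl-1,3,2-dioxaborolan-2-yl)propoxy}dimethylsilane | CC(C)(C)[Si](C)(C)OC[C@@H](CB1OC(C)(C)C(C)(C)O1)c1ccc(OC)c(OC)c1OCOC | intermediate
9 | (2R)-3-{[tert-butyl(dimethyl)silyl]oxy}-2-[3,4-dimethoxy-2-(methoxymethoxy)phenyl]propan-1-ol | CC(C)(C)[Si](C)(C)OC[C@@H](CO)c1ccc(OC)c(OC)c1OCOC | intermediate
10 | {(2S)-3-bromo-2-[3,4-dimethoxy-2-(methoxymethoxy)phenyl]propoxy}(tert-butyl)dimethylsilane | CC(C)(C)[Si](C)(C)OC[C@@H](CBr)c1ccc(OC)c(OC)c1OCOC | intermediate
11 | (2S)-3-bromo-2-[3,4-dimethoxy-2-(methoxymethoxy)phenyl]propan-1-ol | OC[C@@H](CBr)c1ccc(OC)c(OC)c1OCOC | intermediate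
12 | 4,5-dimethoxy-2-(trimethylsilyl)phenyl trifluoromethanesulfonate | COc1cc(OS(=O)(=O)C(F)(F)F)c([Si](C)(C)C)cc1OC | starting material
13 | potassium (2S)-3-bromo-2-[3,4-dimethoxy-2-(methoxymethoxy)phenyl]propan-1-olate | [K+].[O-]C[C@@H](CBr)c1ccc(OC)c(OC)c1OCOC | intermediate
14 | 4,5-dimethoxybenzyne (1,2-didehydro-4,5-dimethoxybenzene) | COC1=CC#CC=C1OC | intermediate
15 | potassium 2-{(2S)-3-bromo-2-[3,4-dimethoxy-2-(methoxymethoxy)phenyl]propoxy}-4,5-dimethoxybenzen-1-ide | [K+].[c-]1cc(OC)c(OC)cc1OC[C@@H](CBr)c2ccc(OC)c(OC)c2OCOC | intermediate
16 | (3S)-3-[3,4-dimethoxy-2-(methoxymethoxy)phenyl]-6,7-dimethoxy-3,4-dihydro-2H-chromene | COCOc1c([C@H]2COc3cc(OC)c(OC)cc3C2)ccc(OC)c1OC | intermediate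
17 | 6-[(3S)-6,7-dimethoxy-3,4-dihydro-2H-chromen-3-yl]-2,3-dimethoxyphenol | COc1ccc([C@H]2COc3cc(OC)c(OC)cc3C2)c(O)c1OC | intermediate
18 | 5-[(3S)-6,7-dimethoxy-3,4-dihydro-2H-chromen-3-yl]-2,3-dimethoxycyclohexa-2,5-diene-1,4-dione | COC1=C(OC)C(=O)C([C@H]2COc3cc(OC)c(OC)cc3C2)=CC1=O | target

## Step count and least certain steps

Total step count: 9. Longest linear sequence: 8 steps (steps 1, 3, 4, 5, 6, 7, 8 and 9, from 1 to 18). Step 2 is a one-step side branch, and 12 is bought.

**Step 7 (key step, new method).** The most likely failures are these:
- Protonation of the aryl anion before ring closure, by moisture or by alcohol that was not fully deprotonated, which would give the open aryl ether instead of the chroman.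
- Four-membered ether closure of the alkoxide before the aryne is available.
- Attack of the alkoxide on the sulfur of the triflate.
- Addition of the aryl anion to a second aryne if the aryne is generated faster than the anion cyclises.

Transient O-silylation of the alkoxide by the precursor should be harmless, since fluoride reverses it.

Fallback, by known chemistry, from 11 back to 16: Mitsunobu etherification of 11 with purchasable 2-bromo-4,5-dimethoxyphenol (COc1cc(O)c(Br)cc1OC; PPh3, DIAD, THF, 0 °C → rt) should give 1-bromo-2-{(2S)-3-bromo-2-[3,4-dimethoxy-2-(methoxymethoxy)phenyl]propoxy}-4,5-dimethoxybenzene F1 without touching the stereocentre. Bromine–lithium exchange at the aryl bromide with tBuLi (2.1 equiv, THF, −100 °C) is much faster than at the alkyl bromide, and warming lets the aryllithium displace the primary bromide (Parham cycloalkylation) to give 16. This costs one extra step and gives up the two-bond annulation, but forms the same ring from the same stereodefined precursor.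

**Step 4 (enantioselective hydroboration).** The likely failures are poor facial selectivity and chain-walking of the cobalt hydride. The ortho-MOM-oxy group twists the aryl ring out of the alkene plane, and the silyloxymethyl arm is bulkier than the methyl group of the usual substrates. Chain-walking would isomerise the allylic ether towards a silyl enol ether. The sense of induction is also not known in advance.

Fallback, by desymmetrisation, from 7 back to 9 or 11:
- Non-selective hydroboration–oxidation of 7 (9-borabicyclo[3.3.1]nonane, THF; H2O2, NaOH) gives racemic 3-{[tert-butyl(dimethyl)silyl]oxy}-2-[3,4-dimethoxy-2-(methoxymethoxy)phenyl]propan-1-ol F2.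
- Desilylation (HF·pyridine, THF) gives the achiral 2-[3,4-dimethoxy-2-(methoxymethoxy)phenyl]propane-1,3-diol F3.
- Lipase-catalysed acetylation (Pseudomonas cepacia lipase, vinyl acetate, tBuOMe, rt) distinguishes the two enantiotopic hydroxymethyl arms.
- If the product is (2S)-3-hydroxy-2-[3,4-dimethoxy-2-(methoxymethoxy)phenyl]propyl acetate F4, silylation (TBSCl, imidazole) gives (2R)-3-{[tert-butyl(dimethyl)silyl]oxy}-2-[3,4-dimethoxy-2-(methoxymethoxy)phenyl]propyl acetate F5, and methanolysis (K2CO3, MeOH, 0 °C) returns 9.
- If the enzyme prefers the other arm and gives (2R)-3-hydroxy-2-[3,4-dimethoxy-2-(methoxymethoxy)phenyl]propyl acetate F6, Appel bromination (CBr4, PPh3) gives (2S)-3-bromo-2-[3,4-dimethoxy-2-(methoxymethoxy)phenyl]propyl acetate F7, and reductive removal of the acetate (iBu2AlH, CH2Cl2, −78 °C) returns 11 directly.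

Either sense of enzyme selectivity is therefore usable.

**Step 9 (phenol to quinone).** The likely failures are these:
- Coupling of the nitroxyl radical at the methoxy-bearing ortho carbon, with loss of methanol towards an ortho-quinone.
- Over-oxidation of the electron-rich ring A.
- Erosion of C3 by quinone to quinone-methide tautomerisation if the medium becomes basic or the product is left in solution.

Fallback, through the hydroquinone, from 17 back to 18: Elbs persulfate oxidation (K2S2O8, KOH aq, pyridine, 0 °C → rt) attacks only the phenolate, at its para carbon, to give potassium 5-[(3S)-6,7-dimethoxy-3,4-dihydro-2H-chromen-3-yl]-4-hydroxy-2,3-dimethoxyphenyl sulfate F8. Acid hydrolysis (HCl aq, 60 °C) gives 2-[(3S)-6,7-dimethoxy-3,4-dihydro-2H-chromen-3-yl]-5,6-dimethoxybenzene-1,4-diol F9, and mild dehydrogenation (Ag2O, Et2O, rt) gives 18. Conversion in the persulfate step is typically incomplete, but unreacted 17 can be recycled.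

**Step 3 (lithiation and Negishi coupling).** The likely failures are competing lithiation beside a methoxy group, incomplete transmetalation, and slow coupling of the hindered, electron-rich arylzinc, which would end in protodemetalation back to 2.

Fallback, with an isolable boron reagent, from 2 back to 7: lithiation of 2 as before and quenching with 2-isopropoxy-4,4,5,5-tetramethyl-1,3,2-dioxaborolane gives 2-[3,4-dimethoxy-2-(methoxymethoxy)phenyl]-4,4,5,5-tetramethyl-1,3,2-dioxaborolane F10. This can be purified, which also removes any regioisomer. Suzuki–Miyaura coupling with 4 (PdCl2(dppf), dppf = 1,1'-bis(diphenylphosphino)ferrocene; K3PO4, dioxane/H2O, 80 °C) then gives 7.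

## Further compounds

F1 | step 7 | 1-bromo-2-{(2S)-3-bromo-2-[3,4-dimethoxy-2-(methoxymethoxy)phenyl]propoxy}-4,5-dimethoxybenzene | COc1cc(OC[C@@H](CBr)c2ccc(OC)c(OC)c2OCOC)c(Br)cc1OC
F2 | step 4 | racemic 3-{[tert-butyl(dimethyl)silyl]oxy}-2-[3,4-dimethoxy-2-(methoxymethoxy)phenyl]propan-1-ol | CC(C)(C)[Si](C)(C)OCC(CO)c1ccc(OC)c(OC)c1OCOC
F3 | step 4 | 2-[3,4-dimethoxy-2-(methoxymethoxy)phenyl]propane-1,3-diol | OCC(CO)c1ccc(OC)c(OC)c1OCOC
F4 | step 4 | (2S)-3-hydroxy-2-[3,4-dimethoxy-2-(methoxymethoxy)phenyl]propyl acetate | CC(=O)OC[C@H](CO)c1ccc(OC)c(OC)c1OCOC
F5 | step 4 | (2R)-3-{[tert-butyl(dimethyl)silyl]oxy}-2-[3,4-dimethoxy-2-(methoxymethoxy)phenyl]propyl acetate | CC(=O)OC[C@H](CO[Si](C)(C)C(C)(C)C)c1ccc(OC)c(OC)c1OCOC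
F6 | step 4 | (2R)-3-hydroxy-2-[3,4-dimethoxy-2-(methoxymethoxy)phenyl]propyl acetate | CC(=O)OC[C@@H](CO)c1ccc(OC)c(OC)c1OCOC
F7 | step 4 | (2S)-3-bromo-2-[3,4-dimethoxy-2-(methoxymethoxy)phenyl]propyl acetate | CC(=O)OC[C@@H](CBr)c1ccc(OC)c(OC)c1OCOC
F8 | step 9 | potassium 5-[(3S)-6,7-dimethoxy-3,4-dihydro-2H-chromen-3-yl]-4-hydroxy-2,3-dimethoxyphenyl sulfate | [K+].[O-]S(=O)(=O)Oc1cc([C@H]2COc3cc(OC)c(OC)cc3C2)c(O)c(OC)c1OC
F9 | step 9 | 2-[(3S)-6,7-dimethoxy-3,4-dihydro-2H-chromen-3-yl]-5,6-dimethoxybenzene-1,4-diol | Oc1cc([C@H]2COc3cc(OC)c(OC)cc3C2)c(O)c(OC)c1OC
F10 | step 3 | 2-[3,4-dimethoxy-2-(methoxymethoxy)phenyl]-4,4,5,5-tetramethyl-1,3,2-dioxaborolane | CC1(C)OB(c2ccc(OC)c(OC)c2OCOC)OC1(C)C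
A1 | alternative 1 | 6,7-dimethoxy-2H-chromene | COc1cc2OCC=Cc2cc1OC
A2 | alternative 1 | 2,3-dimethoxy-1,4-benzoquinone | COC1=C(OC)C(=O)C=CC1=O
A3 | alternative 1 | cis-8-hydroxy-2,3,9,10-tetramethoxypterocarpan, C6a configured as C3 of the target | COc1cc2OC[C@H]3[C@@H](c2cc1OC)Oc1c(OC)c(OC)c(O)cc13
A4 | alternative 2 | [2-(benzyloxy)-3,4-dimethoxyphenyl]acetaldehyde | O=CCc1ccc(OC)c(OC)c1OCc1ccccc1
A5 | alternative 2 | 2-[(benzenesulfonyl)methyl]-4,5-dimethoxyphenol | COc1cc(O)c(CS(=O)(=O)c2ccccc2)cc1OC
A6 | alternative 2 | 3,4-dimethoxy-6-methylidenecyclohexa-2,4-dien-1-one | C=C1C=C(OC)C(OC)=CC1=O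
A7 | alternative 2 | (3S)-3-[2-(benzyloxy)-3,4-dimethoxyphenyl]-6,7-dimethoxy-3,4-dihydro-2H-chromen-2-ol, anomeric mixture at C2 | COc1ccc([C@H]2C(O)Oc3cc(OC)c(OC)cc3C2)c(OCc2ccccc2)c1OC
A8 | alternative 3 | 4-{(2S)-3-hydroxy-2-[3,4-dimethoxy-2-(methoxymethoxy)phenyl]propyl}benzene-1,2-diol | OC[C@@H](Cc1ccc(O)c(O)c1)c1ccc(OC)c(OC)c1OCOC
A9 | alternative 3 | 4-{(2S)-3-hydroxy-2-[3,4-dimethoxy-2-(methoxymethoxy)phenyl]propyl}cyclohexa-3,5-diene-1,2-dione | OC[C@@H](CC1=CC(=O)C(=O)C=C1)c1ccc(OC)c(OC)c1OCOC
A10 | alternative 3 | (3S)-3-[3,4-dimethoxy-2-(methoxymethoxy)phenyl]-3,4-dihydro-2H-chromene-6,7-diol | COCOc1c([C@H]2COc3cc(O)c(O)cc3C2)ccc(OC)c1OC
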